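the same everywhere: J 0.20 M

| charge | D | temperature | remark | time |
|---|---|---|---|---|
| grey | 1.5 mM | 25 °C | run made earlier |  |
| violet | 3.3 mM | 75 °C | run made earlier |  |
| spring | 2.2 mM | 30 °C |  | 6.0 d |
| dawn | 2.2 mM | 120 °C |  | 6.0 d |
| dusk | 2.2 mM | 90 °C |  | 6.0 d |
| noon | 2.2 mM | 60 °C |  | 6.0 d |

- grey (time / d: X / %, J / %): 0.625: 9.6, 92.1; 1.25: 16.0, 83.9; 2.00: 21.9, 77.0; 3.00: 31.8, 66.3; 4.00: 38.8, 59.0
- violet (time / h: X / %, J / %): 1.50: 27.8, 68.4; 3.00: 43.3, 49.6; 5.00: 60.1, 34.0; 8.00: 71.5, 19.3; 10.0: 75.1, 14.6

(scatter of a reading: 1 percentage point)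

- what was read earlier has a scatter of 1 percentage point, one standard deviation

- which flask leads in amount of X, in percent of the J charged ("all alike" within 1.5 percentage points) (spring / dawn / dusk / noon / all alike)
- how much X is there at the end, in percent of the J charged: spring
- how much X is there at the end, in percent of the J charged: dawn
- how much X is there at the end, in percent of the J charged: dusk
- how much X is there at the end, in percent of the J charged: noon

**The gap.** If J only became X, the two readings sum to the charge, so read what is missing at each run's last point, the mass-balance deficit. Grey lacks 2.20% after 4.00 d, barely above the scatter, and violet lacks 10.3% after 10.0 h. Define the leak time τ as the time in which the whole charge goes at that average pace: 182 d for grey, 4.05 d for violet. Assume D plays no part in the leak, and let τ halve at each step of θ in temperature. The two runs give θ = 9.11 K, the leak doubling interval, a rough reading given grey's scatter. Let N be the asked time over τ.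

**Turned round.** Take N under one as my mark of a flask that holds its X: for dawn that asks τ to outlast 6.0 d. Violet, cooler than dawn, already falls short, at 4.05 d. To reverse that, violet's last gap must sit under 6.94%, and it reads 3.4 percentage points above that.

**My reckoning.** Dawn's τ comes to 3.16 h, so N = 45.6. Dusk has N = 4.65, noon 0.474, spring 0.0483. Take the share kept as one over one plus N, as for a loss that thins with its stock: dawn 2.15%, dusk 17.7%, noon 67.9%. This doesn't place spring against noon.

**The forecast.** It holds that “X itself is not being consumed” and names noon as leader, with spring 76%, dawn 27%, dusk 62%, noon 89%. My shares kept for dawn and dusk stand below the forecast's figures for those flasks.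

**The flask.** The leader is noon with 85.2%; spring gives 76.5%, dusk 22.5%, dawn 0.801%.

    J + D ⇌ D + X (K = 3.70, k = 140 M⁻¹ h⁻¹, Ea = 51.0 kJ mol⁻¹, ΔH = −60.0 kJ mol⁻¹)
    2 J → L (k = 0.200 M⁻¹ h⁻¹, Ea = 71.0 kJ mol⁻¹)
    J + X → E (k = 0.200 M⁻¹ h⁻¹, Ea = 98.0 kJ mol⁻¹)
    (constants at 90 °C)

**The cooler neighbour.** Dawn, at N = 45.6, holds 0.801% X beside 54.0% E and 44.2% L. Run the same flask at 95 °C: τ = 21.2 h, N = 6.80, share kept 12.8%. That neighbour ends with 54.9% E, 27.1% L and 13.3% X.

The numbers in the tables were computed with made-up constants; noise was put on by code.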